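**Plan**

- Retrosynthesis: the C8 phenol and the chain alcohol are masked (methyl ether, silyl ether) and a C1'=C2' alkene is reintroduced; the lactone ring is then cut at C4–C4a and O2–C3 in one operation, giving 2-bromo-4,6-dimethoxybenzoic acid and a C13 terminal (E)-1,3-diene, which is cut at its internal double bond into a C10 aldehyde and an allylphosphonate.
- Enabling feature: C4–C3–C1'–C2' is an unbroken four-carbon run through the lactone ring and the side chain, with C4 on arene carbon C4a, C3 on lactone oxygen O2, and C4a ortho to the carboxyl-bearing C8a; this is the imprint of a terminal diene captured by an ortho-halobenzoic acid.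
- Forward: the acid (one step) and the chain-bearing diene (three steps) are made separately; the palladium-catalysed annulation closes the only new ring, the six-membered lactone, and attaches the whole chain in the same step.
- Endgame: alkene saturation, desilylation, and chelation-controlled cleavage of the C8 methyl ether.
- Stereochemistry: C3 is the only stereocentre; it is set in the annulation by the chiral ligand on palladium and is not touched afterwards. Its descriptor changes from S to R on saturation only because C4 and C1' swap priority.

Key step: step 5

Assumption: the sense of induction of the chiral ligand in step 5 cannot be predicted with confidence, so the ligand enantiomer is taken to be the one that delivers the 3S alkenyl lactone; its antipode is equally accessible.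

**Route**

Step 1
Reactants: 1 2-bromo-4,6-dimethoxybenzaldehyde
Product: 2 2-bromo-4,6-dimethoxybenzoic acid
Conditions: NaClO2, NaH2PO4, 2-methyl-2-butene (excess), t-BuOH/THF/H2O, 0 °C to rt
Reagents that add atoms: sodium chlorite, [Na+].[O-]Cl=O
Why: Pinnick oxidation by chlorous acid should convert the aldehyde into the acid without touching the aryl bromide or the ethers, the alkene scavenger trapping hypochlorous acid before it can chlorinate the activated ring.

Step 2
Reactants: 3 decane-1,10-diol
Product: 4 10-(tert-butyldimethylsilyloxy)decan-1-ol
Conditions: TBSCl (1 equiv), imidazole, 3 (3 equiv), THF/DMF, 0 °C to rt; excess diol recovered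
Reagents that add atoms: tert-butyldimethylsilyl chloride, CC(C)(C)[Si](C)(C)Cl
Why: statistical monosilylation of a symmetric primary diol used in excess (imidazole-promoted silyl ether formation) should give mainly the mono-ether, which is separable from the polar diol and the non-polar bis-ether.

Step 3
Reactants: 4 10-(tert-butyldimethylsilyloxy)decan-1-ol
Product: 5 10-(tert-butyldimethylsilyloxy)decanal
Conditions: TEMPO (10 mol %), PhI(OAc)2 (1.1 equiv), CH2Cl2, rt
Reagents that add atoms: none
Why: the TEMPO/oxoammonium-catalysed oxidation of a primary alcohol stops at the aldehyde and leaves the silyl ether alone.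

Step 4
Reactants: 5 10-(tert-butyldimethylsilyloxy)decanal; 6 diethyl allylphosphonate
Product: 8 (E)-tert-butyldimethyl(trideca-10,12-dien-1-yloxy)silane, via lithium beta-oxidophosphonate adduct 7 (not isolated)
Conditions: 6, n-BuLi, THF, −78 °C; then 5; then HMPA, −78 °C to rt
Reagents that add atoms: none
Why: Horner–Wadsworth–Emmons olefination, in which the lithiated allylphosphonate adds through its alpha carbon to the aldehyde and the adduct, once HMPA loosens the lithium chelate, should lose lithium diethyl phosphate by syn elimination through the less crowded trans oxaphosphetane to give the terminal (E)-diene.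

Step 5
Reactants: 2 2-bromo-4,6-dimethoxybenzoic acid; 8 (E)-tert-butyldimethyl(trideca-10,12-dien-1-yloxy)silane
Product: 9 (S)-3-[(E)-11-(tert-butyldimethylsilyloxy)undec-1-en-1-yl]-6,8-dimethoxy-3,4-dihydroisocoumarin
Conditions: Pd2(dba)3 (2.5 mol %), chiral tert-butanesulfinamide-derived monophosphine L* (10 mol %), K3PO4 (2 equiv), 2 (1.3 equiv), degassed 1,4-dioxane, 60 °C; stopped at full conversion of 8
Reagents that add atoms: none
Why: Proposed new method: zerovalent palladium inserts into the C–Br bond of the carboxylate of 2, the arylpalladium adds across the unsubstituted terminal alkene of 8 to form C4–C4a, and the η3-allylpalladium spanning C3–C1'–C2' is captured by the neighbouring carboxylate at C3 to form O2–C3 and release zerovalent palladium. The closest known reaction type is the Larock heteroannulation of 1,3-dienes by ortho-halobenzoic acids (racemic), together with the enantioselective Heck/Tsuji–Trost annulations of ortho-haloanilines and ortho-halophenols; new here is the asymmetric version with a carboxylate as the internal nucleophile. The lactone ring closes by 6-exo attack of the carboxylate oxygen on the proximal allyl terminus, the 8-endo alternative at C2' being disfavoured by ring size. C3 is controlled by the chiral ligand, which selects the diene face in the insertion and hence the face of the allyl terminus that the carboxylate attacks. The step needs insertion at the terminal CH2 (secured by the unhindered diene end, which also leads to the stabilised allyl complex), C–O closure faster than beta-hydride elimination to the aryl diene (secured by the tethered, ionised carboxylate), and no protodecarboxylation of the electron-rich, doubly ortho-substituted acid (secured by silver-free, mildly basic conditions at moderate temperature). The E alkene follows from the syn allyl complex and is in any case erased in step 6.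

Step 6
Reactants: 9 (S)-3-[(E)-11-(tert-butyldimethylsilyloxy)undec-1-en-1-yl]-6,8-dimethoxy-3,4-dihydroisocoumarin
Product: 10 (R)-3-[11-(tert-butyldimethylsilyloxy)undecyl]-6,8-dimethoxy-3,4-dihydroisocoumarin
Conditions: TsNHNH2 (excess, in portions), NaOAc, DME/H2O, reflux
Reagents that add atoms: none
Why: diimide reduction, a concerted metal-free transfer of two hydrogens to the C1'=C2' alkene, cannot cleave the allylic C3–O2 bond and leaves C3 unchanged in space (the descriptor becomes R because the saturated chain now ranks below C4).

Step 7
Reactants: 10 (R)-3-[11-(tert-butyldimethylsilyloxy)undecyl]-6,8-dimethoxy-3,4-dihydroisocoumarin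
Product: 11 (R)-3-(11-hydroxyundecyl)-6,8-dimethoxy-3,4-dihydroisocoumarin
Conditions: HF·pyridine, pyridine, THF, 0 °C to rt
Reagents that add atoms: none
Why: fluoride-mediated desilylation, driven by the strong Si–F bond, should free the primary alcohol under buffered conditions that spare the lactone and the aryl methyl ethers.

Step 8
Reactants: 11 (R)-3-(11-hydroxyundecyl)-6,8-dimethoxy-3,4-dihydroisocoumarin
Product: 13 (R)-8-hydroxy-3-(11-hydroxyundecyl)-6-methoxy-3,4-dihydroisocoumarin, via bis-dichloroboryl ester 12 (not isolated)
Conditions: BCl3 (3.5 equiv), CH2Cl2, −78 °C to 0 °C; then H2O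
Reagents that add atoms: none
Why: chelation-assisted Lewis-acid ether cleavage, in which BCl3 bridges the lactone carbonyl and the peri C8 methoxy oxygen so that chloride removes only that methyl group, while the C6 ether cannot chelate and the alcohol is held as a dichloroborinate that hydrolyses on work-up.

**Compound list**

1 | 2-bromo-4,6-dimethoxybenzaldehyde | COc1cc(Br)c(C=O)c(OC)c1 | starting material
2 | 2-bromo-4,6-dimethoxybenzoic acid | COc1cc(Br)c(C(=O)O)c(OC)c1 | intermediate
3 | decane-1,10-diol | OCCCCCCCCCCO | starting material
4 | 10-(tert-butyldimethylsilyloxy)decan-1-ol | OCCCCCCCCCCO[Si](C)(C)C(C)(C)C | intermediate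
5 | 10-(tert-butyldimethylsilyloxy)decanal | O=CCCCCCCCCCO[Si](C)(C)C(C)(C)C | intermediate
6 | diethyl allylphosphonate | C=CCP(=O)(OCC)OCC | starting material
7 | lithium alkoxide of diethyl [13-(tert-butyldimethylsilyloxy)-4-hydroxytridec-1-en-3-yl]phosphonate, diastereomer mixture, not isolated | [Li+].C=CC(C([O-])CCCCCCCCCO[Si](C)(C)C(C)(C)C)P(=O)(OCC)OCC | intermediate
8 | (E)-tert-butyldimethyl(trideca-10,12-dien-1-yloxy)silane | C=C/C=C/CCCCCCCCCO[Si](C)(C)C(C)(C)C | intermediate
9 | (S)-3-[(E)-11-(tert-butyldimethylsilyloxy)undec-1-en-1-yl]-6,8-dimethoxy-3,4-dihydroisocoumarin | COc1cc(OC)c2c(c1)C[C@@H](/C=C/CCCCCCCCCO[Si](C)(C)C(C)(C)C)OC2=O | intermediate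
10 | (R)-3-[11-(tert-butyldimethylsilyloxy)undecyl]-6,8-dimethoxy-3,4-dihydroisocoumarin | COc1cc(OC)c2c(c1)C[C@@H](CCCCCCCCCCCO[Si](C)(C)C(C)(C)C)OC2=O | intermediate
11 | (R)-3-(11-hydroxyundecyl)-6,8-dimethoxy-3,4-dihydroisocoumarin | COc1cc(OC)c2c(c1)C[C@@H](CCCCCCCCCCCO)OC2=O | intermediate
12 | (R)-8-(dichloroboryloxy)-3-[11-(dichloroboryloxy)undecyl]-6-methoxy-3,4-dihydroisocoumarin, not isolated | COc1cc(OB(Cl)Cl)c2c(c1)C[C@@H](CCCCCCCCCCCOB(Cl)Cl)OC2=O | intermediate
13 | (R)-8-hydroxy-3-(11-hydroxyundecyl)-6-methoxy-3,4-dihydroisocoumarin | COc1cc(O)c2c(c1)C[C@@H](CCCCCCCCCCCO)OC2=O | target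

**Step count and risks**

Total step count: 8. Longest linear sequence: 7 (steps 2 to 8, from decane-1,10-diol).

Steps most likely to fail:

Step 5 (the step labelled as a new method). Enantiomeric purity may erode because zerovalent palladium can re-ionise the allylic C3–O2 bond of the product. Facial discrimination may be weak with a carboxylate nucleophile. The arylpalladium may also be lost to protodecarboxylation, or the allyl complex to beta-hydride elimination.

The fallback uses known chemistry and takes the stereocentre from the chiral pool. It sets out from acid 2 and rejoins the route at lactone 10, so steps 5 and 6 are bypassed. Commercial 10-bromodecan-1-ol would be silylated (TBSCl, imidazole, DMF) to (10-bromodecyloxy)(tert-butyl)dimethylsilane F1. Mg in THF would convert it into [10-(tert-butyldimethylsilyloxy)decyl]magnesium bromide F2. CuI-catalysed opening of (R)-epichlorohydrin at its unsubstituted ring carbon (THF, −40 °C) should give (R)-1-chloro-13-(tert-butyldimethylsilyloxy)tridecan-2-ol F3. NaOH would close this to (R)-tert-butyldimethyl{[11-(oxiran-2-yl)undecyl]oxy}silane F4.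

Acid 2 would be esterified (MeI, K2CO3, DMF) to methyl 2-bromo-4,6-dimethoxybenzoate F5. Bromine–magnesium exchange with i-PrMgCl·LiCl (THF, −20 °C) would give [3,5-dimethoxy-2-(methoxycarbonyl)phenyl]magnesium chloride F6. With catalytic CuI this should open epoxide F4 at its CH2 terminus. The magnesium alkoxide so formed closes onto the neighbouring ester and should deliver lactone 10 with C3 in the R configuration, since the epoxide stereocentre is never touched.

Step 4. The ambident allyl anion may attack through its gamma carbon, the adduct may eliminate incompletely, or the new double bond may form with poor geometric control. The fallback replaces olefination by cross-coupling; it sets out from aldehyde 5 and rejoins at diene 8. Takai iodo-olefination (CHI3, CrCl2, THF/dioxane, 0 °C to rt) should give tert-butyl{[(E)-11-iodoundec-10-en-1-yl]oxy}dimethylsilane F7. Suzuki–Miyaura coupling with vinylboronic acid pinacol ester (Pd(PPh3)4, aqueous K3PO4, THF, 60 °C) would then give 8.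

Step 6. Diimide transfer may stall on the 1,2-disubstituted alkene because diimide disproportionates faster than it reduces. The fallback replaces stoichiometric diimide by homogeneous catalytic hydrogenation; it sets out from 9 and rejoins at 10. H2 (1 to 5 bar) with RhCl(PPh3)3 (5 mol %) in benzene/EtOH at rt should saturate the alkene through a rhodium dihydride, which does not ionise the allylic C–O bond. This fallback makes no new compound.

**Further compounds**

F1 | step 5 | (10-bromodecyloxy)(tert-butyl)dimethylsilane | BrCCCCCCCCCCO[Si](C)(C)C(C)(C)C
F2 | step 5 | [10-(tert-butyldimethylsilyloxy)decyl]magnesium bromide | Br[Mg]CCCCCCCCCCO[Si](C)(C)C(C)(C)C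
F3 | step 5 | (R)-1-chloro-13-(tert-butyldimethylsilyloxy)tridecan-2-ol | ClC[C@@H](CCCCCCCCCCCO[Si](C)(C)C(C)(C)C)O
F4 | step 5 | (R)-tert-butyldimethyl{[11-(oxiran-2-yl)undecyl]oxy}silane | C1[C@@H](CCCCCCCCCCCO[Si](C)(C)C(C)(C)C)O1
F5 | step 5 | methyl 2-bromo-4,6-dimethoxybenzoate | COc1cc(Br)c(C(=O)OC)c(OC)c1
F6 | step 5 | [3,5-dimethoxy-2-(methoxycarbonyl)phenyl]magnesium chloride | COc1cc([Mg]Cl)c(C(=O)OC)c(OC)c1
F7 | step 4 | tert-butyl{[(E)-11-iodoundec-10-en-1-yl]oxy}dimethylsilane | I/C=C/CCCCCCCCCO[Si](C)(C)C(C)(C)C
F0 | step 6 | none | none
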